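**Retrosynthetic overview**

- The strategy rests on the C5–C10 bond shared by rings A and B and the pattern around it: equatorial O1 on C1, axial C14 on C10, H5 trans to C14, and next to C5 the O-bearing quaternary C4 carrying C15. This is what remains when C5 of a 4E-alkene in a ten-membered germacrane attacks C10 of a trans-1,10-epoxide across the ring and C15 then loses a proton.
- The orthoester cage (C1' bound to O4, O6, O15) is made last, from tetrol 14 and cinnamaldehyde 15, by acetal formation and oxidation of the acetal C–H. O4 and O15 come from β-face dihydroxylation of C4=C15.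
- Rings A and B are formed together, by one C5–C10 bond, from 1,10-epoxygermacr-4E-ene 10.
- Epoxide 10 comes from germacradiene 9 by outer-face epoxidation of C1=C10. Diene 9 comes from epoxygermacrenol 6 by silylation, isopropenyl hydrogenation and stereospecific removal of a 4,5-epoxide.
- The ten-membered ring is made first, at C6–C7, by intramolecular palladium/zinc allylation of chloro epoxy aldehyde 4. Its epoxide, from Sharpless epoxidation of farnesol 1, is a temporary stereocontrol element that fixes C6 and C7 in absolute terms. Ring order: ten-membered ring, then rings A and B, then the two cage rings.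

Key step: step 9

Remark: germacrane/eudesmane numbering is used throughout; the α face is the face of C14 (with C15 and O1), the β face carries H5, O4, O6 and the isopropyl group.
Remark: C10 of 3 and 4 (farnesane numbering) is an epimeric mixture; this centre disappears when the allyl metal forms in step 4.
Remark: acetal 17 is expected as both epimers at the acetal carbon and may contain the 4,6-O-regioisomer; all of these should converge on the same cation in step 13.

**Step 1**
Reactants: 1 (2E,6E)-farnesol
Product: 2 (2S,3S)-2,3-epoxy-(6E)-farnesol
Conditions: Ti(OiPr)4 (5 mol%), L-(+)-diethyl tartrate (6 mol%), t-BuOOH, 4 Å MS, CH2Cl2, −20 °C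
Reagents that add atoms: tert-butyl hydroperoxide, CC(C)(C)OO
Why: Sharpless asymmetric epoxidation touches only the allylic-alcohol alkene, and the titanium–L-(+)-tartrate catalyst delivers oxygen to the face that gives the (2S,3S)-epoxide (as with geraniol), which sets the temporary centres that later control C6 and C7.

**Step 2**
Reactants: 2 (2S,3S)-2,3-epoxy-(6E)-farnesol
Product: 3 (2S,3S,6E)-10-chloro-2,3-epoxy-3,7,11-trimethyldodeca-6,11-dien-1-ol (10RS)
Conditions: PhSeCl (10 mol%), N-chlorosuccinimide (1.1 equiv), CH2Cl2, 0 °C to rt
Reagents that add atoms: N-chlorosuccinimide, O=C1CCC(=O)N1Cl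
Why: Selenium-catalysed allylic chlorination with double-bond transposition (selenenyl chloride addition, chlorination at selenium, elimination toward the methyl group) should favour the terminal isopropylidene unit as the most accessible trisubstituted alkene; the new C10 centre is left uncontrolled because step 4 erases it.

**Step 3**
Reactants: 3 (2S,3S,6E)-10-chloro-2,3-epoxy-3,7,11-trimethyldodeca-6,11-dien-1-ol
Product: 4 (2R,3S,6E)-10-chloro-2,3-epoxy-3,7,11-trimethyldodeca-6,11-dienal (10RS)
Conditions: TEMPO (10 mol%), PhI(OAc)2 (1.2 equiv), CH2Cl2, rt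
Reagents that add atoms: none
Why: Oxoammonium (TEMPO) oxidation of the primary alcohol stops at the aldehyde under near-neutral conditions, so the epoxide, the allylic chloride and the configuration of C2 (descriptor changes to R only through the priority rules) should be preserved.

**Step 4**
Reactants: 4 (2R,3S,6E)-10-chloro-2,3-epoxy-3,7,11-trimethyldodeca-6,11-dienal
Product: 6 (4S,5S,6R,7S)-4,5-epoxygermacra-1(10)E,11-dien-6-ol, via allylzinc aldehyde 5 (not isolated)
Conditions: Pd(PPh3)4 (10 mol%), Et2Zn (3.5 equiv), DMA, slow addition of 4 to 0.005 M, rt; aq. NH4Cl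
Reagents that add atoms: none
Why: Palladium-catalysed umpolung allylation (Barbier-type macrocyclisation): zerovalent palladium ionises the allylic chloride, Et2Zn turns the π-allyl complex into allylzinc 5, and its γ-carbon (C7) adds to the aldehyde carbon (C6) at high dilution; zinc held between the aldehyde oxygen and the neighbouring epoxide oxygen should fix the aldehyde face (5S,6R, threo), and the forming ten-membered ring admits the cyclic zinc transition state only with the C8 tether pseudo-axial, which places isopropenyl cis to O6 (7S), the known outcome for 2,3-epoxyfarnesal-derived allyl halides.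

**Step 5**
Reactants: 6 (4S,5S,6R,7S)-4,5-epoxygermacra-1(10)E,11-dien-6-ol
Product: 7 (4S,5S,6R,7S)-6-(tert-butyldimethylsilyloxy)-4,5-epoxygermacra-1(10)E,11-diene
Conditions: TBSOTf (1.5 equiv), 2,6-lutidine (3 equiv), CH2Cl2, −78 to 0 °C
Reagents that add atoms: tert-butyldimethylsilyl triflate, CC(C)(C)[Si](C)(C)OS(=O)(=O)C(F)(F)F
Why: Silyl triflate silylation of the hindered secondary alcohol under buffered, cold conditions should leave the epoxide closed; the TBS group later deactivates and screens C4=C5 and enforces the allylic-strain conformer of the key step.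

**Step 6**
Reactants: 7 (4S,5S,6R,7S)-6-(tert-butyldimethylsilyloxy)-4,5-epoxygermacra-1(10)E,11-diene
Product: 8 (4S,5S,6R,7S)-6-(tert-butyldimethylsilyloxy)-4,5-epoxygermacr-1(10)E-ene
Conditions: H2 (1 atm), RhCl(PPh3)3 (10 mol%), benzene, rt
Reagents that add atoms: none
Why: Homogeneous hydrogenation with RhCl(PPh3)3 reduces the 1,1-disubstituted isopropenyl alkene and should leave the trisubstituted C1=C10 alkene and the epoxide untouched; no stereocentre is created.

**Step 7**
Reactants: 8 (4S,5S,6R,7S)-6-(tert-butyldimethylsilyloxy)-4,5-epoxygermacr-1(10)E-ene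
Product: 9 (6R,7S)-6-(tert-butyldimethylsilyloxy)germacra-1(10)E,4E-diene
Conditions: WCl6 (3 equiv), n-BuLi (6 equiv), THF, −78 °C to rt; then 8, rt
Reagents that add atoms: none
Why: Tungsten-mediated epoxide deoxygenation (WCl6/n-BuLi) passes through an oxametallacycle that releases the alkene with retention, so the trans-epoxide should return the 4E-alkene without touching C6, C7, the silyl ether or C1=C10, at a temperature well below that of the germacradiene Cope rearrangement.

**Step 8**
Reactants: 9 (6R,7S)-6-(tert-butyldimethylsilyloxy)germacra-1(10)E,4E-diene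
Product: 10 (1S,10S,6R,7S)-6-(tert-butyldimethylsilyloxy)-1,10-epoxygermacr-4E-ene
Conditions: m-CPBA (1.0 equiv), NaHCO3 (solid), CH2Cl2, −40 to −20 °C
Reagents that add atoms: m-chloroperoxybenzoic acid, OOC(=O)c1cccc(Cl)c1
Why: Prilezhaev epoxidation should choose C1=C10, the more electron-rich and open alkene, because C4=C5 is inductively deactivated and screened on its outer face by the allylic OTBS group; the peracid attacks the outer face of the crossed conformer in which C14 lies on the same side as C15 (the orientation of C4=C5 being fixed by C6), which sets C1 and C10 as (1S,10S).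

**Step 9**
Reactants: 10 (1S,10S,6R,7S)-6-(tert-butyldimethylsilyloxy)-1,10-epoxygermacr-4E-ene
Product: 12 (1S,5R,6R,7S,10S)-6-(tert-butyldimethylsilyloxy)eudesm-4(15)-en-1-ol, via C4 eudesmyl cation 11 (not isolated)
Conditions: Me2AlCl (1.5 equiv), CH2Cl2, −78 °C; aq. Rochelle salt
Reagents that add atoms: none
Why: Me2AlCl binds the epoxide oxygen and the C10–O bond ionises while the C4=C5 π bond attacks C10 through C5 from the side opposite the departing oxygen, giving tertiary C4 cation 11, which loses a C15 proton to an aluminium-bound methyl (as methane) so that the exocyclic alkene forms and no free acid remains to isomerise it; C1 keeps its oxygen and configuration. The closest known reaction type is the acid-induced transannular cyclisation of germacrene 1(10)-epoxides to 1-hydroxyeudesm-4(15)-enes, an epoxide-initiated cation–olefin cyclisation. The single C5–C10 bond closes ring A in a 6-endo mode (C4 and C5 both lie inside the ring, and the breaking epoxide C–O bond is endocyclic to it) and ring B in a 6-exo mode (the cationic C4 lies outside it), both through the crossed chair–chair conformer. C10 is set by inversion at the epoxide carbon, which with the E-epoxide leaves C14 axial on the α face and O1 equatorial, and C5 is set by the alkene face turned toward C10: allylic 1,3-strain between C15 and the C6 substituents keeps H6 in the alkene plane and the OTBS group outside the ring, so C6 (R) exposes the face that puts H5 β, trans to C14. The step needs trans-fusion and loss of the C15 proton rather than the C3 proton, a hydride shift from C5 or capture of the cation; trans-fusion is secured because the (1S,10S)-epoxide was installed on the conformer that cyclises, the C6 silyloxy group disfavours a cation at C5, and the proton-scavenging Lewis acid at −78 °C should remove the most accessible methyl proton irreversibly.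

**Step 10**
Reactants: 12 (1S,5R,6R,7S,10S)-6-(tert-butyldimethylsilyloxy)eudesm-4(15)-en-1-ol
Product: 13 (1S,5R,6R,7S,10S)-eudesm-4(15)-ene-1,6-diol (1α-OH, 6β-OH)
Conditions: Bu4NF (3 equiv), THF, 50 °C
Reagents that add atoms: none
Why: Fluoride desilylation under basic conditions should free O6 without moving the exocyclic alkene into the ring, and it opens the β face of C4=C15 for the next step.

**Step 11**
Reactants: 13 (1S,5R,6R,7S,10S)-eudesm-4(15)-ene-1,6-diol
Product: 14 (1S,4S,5R,6R,7S,10S)-eudesmane-1,4,6,15-tetrol (1α,4β,6β-OH, 15-CH2OH on the α face)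
Conditions: OsO4 (5 mol%), NMO (2 equiv), acetone/H2O 4:1, rt
Reagents that add atoms: osmium tetroxide, O=[Os](=O)(=O)=O; N-methylmorpholine N-oxide, C[N+]1([O-])CCOCC1
Why: Upjohn dihydroxylation (syn addition through the osmate ester): the α face of C4=C15 is blocked by the 1,3-diaxial C14 methyl on C10, so osmium should add from the β face and set C4 with an equatorial β-hydroxyl and an axial α-CH2OH (4S).

**Step 12**
Reactants: 14 (1S,4S,5R,6R,7S,10S)-eudesmane-1,4,6,15-tetrol; 15 (E)-cinnamaldehyde
Product: 17 4,15-O-[(E)-3-phenylprop-2-enylidene] acetal of tetrol 14, via cinnamaldehyde dimethyl acetal 16 (not isolated)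
Conditions: 15 (1.2 equiv), HC(OMe)3, CSA (5 mol%), MeOH, rt; concentrate; then 14, DMF, 40 °C, reduced pressure
Reagents that add atoms: none
Why: Acid-catalysed transacetalisation through the dimethyl acetal made in the flask should join the primary O15 and the adjacent tertiary O4 in a five-membered dioxolane; the acetal carbon forms as both epimers, which is harmless because it becomes trigonal in step 13.

**Step 13**
Reactants: 17 4,15-O-[(E)-3-phenylprop-2-enylidene] acetal of tetrol 14
Product: 19 target orthoester CNP0190302.1, via styryl dioxolanylium cation 18 (not isolated)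
Conditions: DDQ (1.5 equiv), 2,6-di-tert-butylpyridine, 4 Å MS, CH2Cl2, 0 °C to rt
Reagents that add atoms: none
Why: Proposed new method: DDQ should abstract the hydride of the acetal C–H, which is allylic to the styryl group and flanked by two oxygens, to give the conjugated 2-styryl-1,3-dioxolan-2-ylium cation 18, which the free 6β-hydroxyl held next to it on the trans-decalin captures in a six-membered closure (in a regioisomeric acetal the free hydroxyl does the same), so the orthoester carbon can only take the configuration of the cage; the closest known reaction type is the DDQ oxidation of p-methoxybenzylidene acetals bearing a neighbouring hydroxyl to orthoesters, together with DDQ oxidation of cinnamyl ethers.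

**Compound list**

1 | (2E,6E)-farnesol | CC(C)=CCC/C(C)=C/CC/C(C)=C/CO | starting material
2 | (2S,3S)-2,3-epoxy-(6E)-farnesol | OC[C@@H]1O[C@@]1(C)CC/C=C(\C)CCC=C(C)C | intermediate
3 | (2S,3S,6E)-10-chloro-2,3-epoxy-3,7,11-trimethyldodeca-6,11-dien-1-ol (10RS) | OC[C@@H]1O[C@@]1(C)CC/C=C(\C)CCC(Cl)C(C)=C | intermediate
4 | (2R,3S,6E)-10-chloro-2,3-epoxy-3,7,11-trimethyldodeca-6,11-dienal (10RS) | O=C[C@@H]1O[C@@]1(C)CC/C=C(\C)CCC(Cl)C(C)=C | intermediate
5 | ethylzinc σ-allyl derivative of the epoxy aldehyde, zinc on C12 (not isolated) | O=C[C@@H]1O[C@@]1(C)CC/C=C(\C)CCC=C(C)C[Zn]CC | intermediate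
6 | (4S,5S,6R,7S)-4,5-epoxygermacra-1(10)E,11-dien-6-ol (O6 and isopropenyl cis) | C=C(C)[C@@H]1CC/C(C)=C/CC[C@]2(C)O[C@H]2[C@@H]1O | intermediate
7 | (4S,5S,6R,7S)-6-(tert-butyldimethylsilyloxy)-4,5-epoxygermacra-1(10)E,11-diene | C=C(C)[C@@H]1CC/C(C)=C/CC[C@]2(C)O[C@H]2[C@@H]1O[Si](C)(C)C(C)(C)C | intermediate
8 | (4S,5S,6R,7S)-6-(tert-butyldimethylsilyloxy)-4,5-epoxygermacr-1(10)E-ene | CC(C)[C@@H]1CC/C(C)=C/CC[C@]2(C)O[C@H]2[C@@H]1O[Si](C)(C)C(C)(C)C | intermediate
9 | (6R,7S)-6-(tert-butyldimethylsilyloxy)germacra-1(10)E,4E-diene | CC(C)[C@@H]1CC/C(C)=C/CC/C(C)=C/[C@@H]1O[Si](C)(C)C(C)(C)C | intermediate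
10 | (1S,10S,6R,7S)-6-(tert-butyldimethylsilyloxy)-1,10-epoxygermacr-4E-ene | CC(C)[C@@H]1CC[C@]2(C)O[C@H]2CC/C(C)=C/[C@@H]1O[Si](C)(C)C(C)(C)C | intermediate
11 | C4 eudesmyl cation with O1 bound to chlorodimethylaluminate (not isolated) | CC(C)[C@@H]1CC[C@@]2(C)[C@H]([C@@H]1O[Si](C)(C)C(C)(C)C)[C+](C)CC[C@@H]2O[Al-](C)(C)Cl | intermediate
12 | (1S,5R,6R,7S,10S)-6-(tert-butyldimethylsilyloxy)eudesm-4(15)-en-1-ol (1α-OH, H5 β, C14 α, 6β-OTBS, 7β-isopropyl) | CC(C)[C@@H]1CC[C@@]2(C)[C@H]([C@@H]1O[Si](C)(C)C(C)(C)C)C(=C)CC[C@@H]2O | intermediate
13 | (1S,5R,6R,7S,10S)-eudesm-4(15)-ene-1,6-diol | CC(C)[C@@H]1CC[C@@]2(C)[C@H]([C@@H]1O)C(=C)CC[C@@H]2O | intermediate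
14 | (1S,4S,5R,6R,7S,10S)-eudesmane-1,4,6,15-tetrol | CC(C)[C@@H]1CC[C@@]2(C)[C@H]([C@@H]1O)[C@](O)(CO)CC[C@@H]2O | intermediate
15 | (E)-cinnamaldehyde | O=C/C=C/c1ccccc1 | starting material
16 | (E)-cinnamaldehyde dimethyl acetal (not isolated) | COC(OC)/C=C/c1ccccc1 | intermediate
17 | 4,15-O-[(E)-3-phenylprop-2-enylidene] acetal of 14 (both epimers at the acetal carbon) | CC(C)[C@@H]1CC[C@@]2(C)[C@H]([C@@H]1O)[C@]1(COC(/C=C/c3ccccc3)O1)CC[C@@H]2O | intermediate
18 | 2-styryl-1,3-dioxolan-2-ylium cation from 17 (not isolated) | CC(C)[C@@H]1CC[C@@]2(C)[C@H]([C@@H]1O)[C@]1(CO[C+](/C=C/c3ccccc3)O1)CC[C@@H]2O | intermediate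
19 | CNP0190302.1, (1S,4S,5R,6R,7S,10S)-eudesmane-1,4,6,15-tetrol 4,6,15-ortho-(E)-cinnamate | CC(C)[C@@H]1CC[C@@]2(C)[C@@H]3[C@@H]1O[C@]1(/C=C/c4ccccc4)OC[C@@]3(CC[C@@H]2O)O1 | target

**Step count**

Total: 13 steps. Longest linear sequence: 13 steps, from farnesol 1; cinnamaldehyde 15 enters at step 12 without prior steps.

**Steps most likely to fail**

1. Step 13 (proposed new method). Hydride abstraction from the alkenyl acetal may be too slow, the cation may be intercepted by traces of water to give hydroxy cinnamates, or the hydroquinone may open the acid-labile cage. The fallback uses known chemistry and sets out from tetrol 14. Commercial (E)-cinnamonitrile (N#C/C=C/c1ccccc1) is converted by the Pinner reaction (dry HCl, MeOH, Et2O, 0 °C) into methyl (E)-cinnamimidate hydrochloride F1. F1 is alcoholysed in MeOH at rt to trimethyl ortho-(E)-cinnamate F2. Tetrol 14 and F2, with pyridinium p-toluenesulfonate (cat.) in CH2Cl2 over 4 Å MS, should undergo acid-catalysed transorthoesterification at O15, O4 and O6, driven by loss of methanol. The fallback comes back to the route at target 19 and bypasses 17.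

2. Step 9 (key step). The cation may lose the C3 proton and give the endocyclic alkene, may be captured by chloride, or the silyl ether may be lost under the Lewis acid. The fallback sets out from epoxide 10 and forms the same C5–C10 bond by a radical pathway: Cp2TiCl (trivalent titanium, from Cp2TiCl2 and Mn dust), THF, rt. Homolytic opening of the epoxide gives the tertiary C10 radical with O1 on titanium, this adds across the ring to C5, and the C4 radical is trapped by a second Cp2TiCl and eliminates toward C15. This is known for 1,10-epoxygermacranolides and gives the exocyclic alkene selectively. It comes back to the route at 12 and makes no new isolated compound.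

3. Step 8. Facial selectivity may be poor if the peracid also reacts through the parallel conformer, some C4=C5 epoxidation may compete, and the benzoic acid formed may start the transannular cyclisation early. The fallback sets out from diene 9 and replaces substrate control by catalyst control under basic conditions: Shi epoxidation with the L-fructose-configured ketone (1,2:4,5-di-O-isopropylidene-L-erythro-2,3-hexodiulo-2,6-pyranose, from L-sorbose), Oxone, K2CO3 buffer at pH 10.5, MeCN/dimethoxymethane/H2O, 0 °C. This catalyst enantiomer gives (S,S)-epoxides from E-trisubstituted alkenes, which matches the required (1S,10S) configuration. It comes back to the route at 10 and makes no new compound.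

**Further compounds**

F1 | step 13 | methyl (E)-cinnamimidate hydrochloride | COC(=[NH2+])/C=C/c1ccccc1.[Cl-]
F2 | step 13 | trimethyl ortho-(E)-cinnamate | COC(OC)(OC)/C=C/c1ccccc1
F0 | step 9 | none | none
F0 | step 8 | none | none
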